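**Assumption:** the target SMILES has no stereocentres and no E/Z-defined alkenes (the prenyl alkenes are trisubstituted with two identical methyls), so the molecule is achiral and "single enantiomer" needs no stereocontrol. The only selectivity issue is linear versus reverse prenyl regiochemistry.

## Retrosynthetic overview

1. Target ⇐ MOM removal ⇐ one-pot double, linear-selective sp2–sp3 Suzuki–Miyaura prenylation of a 3',5'-dibromoisoflavone with prenyl-Bpin. This is the key step: both acid-sensitive prenyl groups go on last, onto the finished isoflavone.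
2. 3',5'-Dibromogenistein ⇐ C-ring closure by one-carbon insertion (DMF/MsCl/BF3) on a deoxybenzoin.
3. Deoxybenzoin ⇐ BF3-mediated Friedel–Crafts acylation of phloroglucinol with 3,5-dibromo-4-hydroxyphenylacetic acid (from 4-hydroxyphenylacetic acid and Br2).
4. Ring order: rings A and B are purchased aromatics; only ring C (the 4-pyranone) is built. This avoids the usual 3-iodochromone plus pre-prenylated arylboronate Suzuki route.

## Route

**Step 1**
Reactants: 1, 4-hydroxyphenylacetic acid
Product: 2, 3,5-dibromo-4-hydroxyphenylacetic acid
Conditions: Br2 (2.1 equiv), AcOH, rt, 3 h; aq NaHSO3 quench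
Reagents that add atoms: bromine, BrBr
Why: Electrophilic aromatic bromination; the phenol OH directs to both ortho positions (para is blocked) and the CH2CO2H side chain is inert under these conditions.

**Step 2**
Reactants: 2, 3,5-dibromo-4-hydroxyphenylacetic acid; 3, phloroglucinol (anhydrous)
Product: 4, 2-(3,5-dibromo-4-hydroxyphenyl)-1-(2,4,6-trihydroxyphenyl)ethan-1-one (deoxybenzoin)
Conditions: BF3·OEt2 (neat, excess), 80 °C, 2 h; then aq NaOAc
Reagents that add atoms: none
Why: BF3-mediated Friedel–Crafts (Hoesch-type) C-acylation of the very electron-rich, C3-symmetric phloroglucinol, so there is no regiochemical issue; the product is held as a deactivated BF2 chelate, which stops at mono-acylation.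

**Step 3**
Reactants: 4, deoxybenzoin
Product: 5, 3-(3,5-dibromo-4-hydroxyphenyl)-5,7-dihydroxy-4H-chromen-4-one (3',5'-dibromogenistein)
Conditions: BF3·OEt2, DMF, then MsCl (3 equiv) in DMF, 50 → 80 °C, 2 h; aqueous work-up. Can be telescoped with step 2 in one pot.
Reagents that add atoms: N,N-dimethylformamide, CN(C)C=O (supplies C-2 as CH)
Why: Vilsmeier-type formylation of the activated benzylic methylene followed by cyclodehydration onto an ortho OH (deoxybenzoin-to-isoflavone ring closure); the two ortho OH groups are equivalent, so only one isoflavone can form.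

**Step 4**
Reactants: 5, 3',5'-dibromogenistein
Product: 6, 3-[3,5-dibromo-4-(methoxymethoxy)phenyl]-5-hydroxy-7-(methoxymethoxy)-4H-chromen-4-one
Conditions: MOMCl (2.3 equiv), i-Pr2NEt (3 equiv), DMF, 0 °C → rt
Reagents that add atoms: chloromethyl methyl ether, COCCl
Why: O-alkylation of the two acidic, non-chelated phenols (7-OH and 4'-OH); the 5-OH is hydrogen-bonded to C4=O and stays free under amine-base conditions.

**Step 5 (key step)**
Reactants: 6, dibromide; 7, prenylboronic acid pinacol ester [4,4,5,5-tetramethyl-2-(3-methylbut-2-en-1-yl)-1,3,2-dioxaborolane] (3 equiv)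
Product: 8, 5-hydroxy-7-(methoxymethoxy)-3-[4-(methoxymethoxy)-3,5-bis(3-methylbut-2-en-1-yl)phenyl]-4H-chromen-4-one
Conditions: Pd-PEPPSI-IPent (5 mol %), 3 M aq K3PO4 (6 equiv), THF, degassed, 65 °C
Reagents that add atoms: 7, prenyl-Bpin, CC(C)=CCB1OC(C)(C)C(C)(C)O1 (supplies both C5 prenyl units)
Why: Double allyl–aryl Suzuki–Miyaura coupling; with a very bulky NHC–Pd catalyst the allyl-Pd(Ar) intermediate equilibrates (σ–π–σ) and reductively eliminates at the unhindered CH2 terminus, giving the linear Ar–CH2–CH=CMe2 product and not the reverse-prenyl isomer. Each C–Br has only one ortho substituent (OMOM), the allylboronate does not add to the vinylogous-ester carbonyl, and the 5-phenoxide formed under the base protects the pyranone from hydroxide ring-opening.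

**Step 6**
Reactants: 8, bis-MOM diprenyl isoflavone
Product: 9, 3',5'-diprenylgenistein [5,7-dihydroxy-3-[4-hydroxy-3,5-bis(3-methylbut-2-en-1-yl)phenyl]-4H-chromen-4-one]
Conditions: 3 M aq HCl, MeOH/THF, 45 °C, 2–3 h (TLC-monitored, stopped at completion)
Reagents that add atoms: none
Why: Acid-catalysed hydrolysis of the two MOM acetals is much faster than protonation of the trisubstituted alkenes, so the o-prenylphenol survives if the reaction is stopped promptly. No stereocentre is created anywhere in the route.

## Compound list

1 | 4-hydroxyphenylacetic acid | O=C(O)Cc1ccc(O)cc1 | starting material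
2 | 3,5-dibromo-4-hydroxyphenylacetic acid | O=C(O)Cc1cc(Br)c(O)c(Br)c1 | intermediate
3 | phloroglucinol | Oc1cc(O)cc(O)c1 | starting material
4 | 2-(3,5-dibromo-4-hydroxyphenyl)-1-(2,4,6-trihydroxyphenyl)ethan-1-one | O=C(Cc1cc(Br)c(O)c(Br)c1)c1c(O)cc(O)cc1O | intermediate
5 | 3',5'-dibromogenistein | O=c1c(-c2cc(Br)c(O)c(Br)c2)coc2cc(O)cc(O)c12 | intermediate
6 | 7,4'-di-O-MOM-3',5'-dibromogenistein | COCOc1cc(O)c2c(c1)occ(-c1cc(Br)c(OCOC)c(Br)c1)c2=O | intermediate
7 | prenylboronic acid pinacol ester | CC(C)=CCB1OC(C)(C)C(C)(C)O1 | starting material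
8 | 7,4'-di-O-MOM-3',5'-diprenylgenistein | COCOc1cc(O)c2c(c1)occ(-c1cc(CC=C(C)C)c(OCOC)c(CC=C(C)C)c1)c2=O | intermediate
9 | 3',5'-diprenylgenistein | CC(C)=CCc1cc(-c2coc3cc(O)cc(O)c3c2=O)cc(CC=C(C)C)c1O | target

## Summary

**Total steps:** 6 (5 operations if steps 2 and 3 are telescoped).
**Longest linear sequence:** 6, from 4-hydroxyphenylacetic acid.

**Three steps most likely to fail, with fallbacks:**

1. **Step 5 (double prenyl Suzuki).** Risks are α/γ (linear versus reverse-prenyl) leakage, mono-coupling or protodebromination, and base-induced pyranone opening. Fallback: couple 6 twice with allyl-Bpin or allyl-SnBu3, where no regiochemical ambiguity exists, to give the 3',5'-diallyl isoflavone. Then convert both allyl groups to prenyl by double olefin cross-metathesis with 2-methyl-2-butene (Grubbs II), and deprotect.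

2. **Step 6 (MOM removal).** The risk is acid-catalysed cyclisation of the 4'-OH onto a prenyl alkene, giving a 2,2-dimethylchroman. Fallback: change the protecting-group strategy at step 4 to silyl ethers (TIPS on 7-OH and 4'-OH) and finish with fluoride (TBAF/AcOH), so no Brønsted acid touches the o-prenylphenol.

3. **Step 3 (BF3/DMF/MsCl ring closure on the dibromophenol deoxybenzoin).** Risks are O-sulfonylation or O-formylation of the acidic 2,6-dibromophenol and incomplete cyclisation. Fallback: reach 6 convergently instead. Make 5-hydroxy-7-(methoxymethoxy)-3-iodochromone from 2,4,6-trihydroxyacetophenone (bis-MOM protection; DMF-DMA enaminone; I2 cyclisation, which also cleaves the peri 5-OMOM). Couple it chemoselectively at C–I over C–Br at rt with [3,5-dibromo-4-(methoxymethoxy)phenyl]boronic acid, then continue from step 5.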